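**Retrosynthetic overview**

1. The last disconnection is the C11′–C12′ single bond between the terminal side-chain CH2 and the vinylic CH of the (Z)-C12′=C13′ alkene. It gives two electrophiles, (R)-2-(11-bromoundecyl)-6-methyl-2,3-dihydro-4H-pyran-4-one and (Z)-1-bromodec-1-ene, which are joined by a nickel-catalysed reductive cross-electrophile coupling (alkenylnickel plus primary alkyl radical).
2. Enabling feature: the sp3 carbon of this bond is an unbranched primary CH2 held eleven methylenes away from C2 of the only ring, so its radical cannot reach the ring enone (C4=O, C5=C6) and the C2 stereocentre is a spectator. The sp2 carbon is a vinylic CH of a non-conjugated 1,2-dialkyl alkene, whose Z geometry can be set beforehand and carried through on nickel.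
3. The dihydropyranone ring (the only ring) is formed before the coupling, by a BINOL–titanium-catalysed Mukaiyama aldol/cyclisation (formal hetero-Diels–Alder reaction) of 12-bromododecanal with the acetylacetone-derived 1-methoxy-3-silyloxy diene; this step sets C2 as R.
4. The Z-alkenyl bromide comes from dec-1-yne by bromination and syn-hydroboration/protonolysis.

Key step: step 7

Assumption: the catalyst from Ti(OiPr)4 and (S)-BINOL is taken to deliver the diene to the Si face of the unbranched aldehyde, by analogy with BINOL–titanium-catalysed allylstannane additions to aldehydes; this gives R at C2, and (R)-BINOL would be used instead if the sense proves opposite.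

**Route**

Step 1
Reactants: 1 pentane-2,4-dione (acetylacetone)
Product: 2 (E)-4-methoxypent-3-en-2-one
Conditions: HC(OMe)3, MeOH, p-TsOH (cat.), rt to 50 °C; distillation
Reagents that add atoms: trimethyl orthoformate, COC(OC)OC
Why: Acid-catalysed enol ether formation: the orthoformate turns one carbonyl of the β-diketone into its dimethyl ketal, which loses methanol to give the conjugated β-methoxy enone as the more stable E isomer; no stereocentre is formed.

Step 2
Reactants: 2 (E)-4-methoxypent-3-en-2-one
Product: 3 (E)-4-methoxy-2-(trimethylsilyloxy)penta-1,3-diene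
Conditions: LDA, THF, −78 °C; then TMSCl, −78 °C to rt; non-aqueous work-up, distillation
Reagents that add atoms: chlorotrimethylsilane, C[Si](C)(C)Cl
Why: Kinetic deprotonation of the acetyl CH3 by LDA gives the cross-conjugated lithium dienolate, and O-silylation (silyl enol ether formation) should give the electron-rich diene with the C3=C4 geometry unchanged.

Step 3
Reactants: 4 12-bromododecan-1-ol
Product: 5 12-bromododecanal
Conditions: TEMPO (10 mol%), PhI(OAc)2 (1.1 equiv), CH2Cl2, rt
Reagents that add atoms: none
Why: TEMPO/PhI(OAc)2 oxidation through the oxoammonium salt should convert the primary alcohol into the aldehyde without over-oxidation and leave the primary bromide untouched.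

Step 4
Reactants: 5 12-bromododecanal; 3 (E)-4-methoxy-2-(trimethylsilyloxy)penta-1,3-diene
Product: 7 (R)-2-(11-bromoundecyl)-6-methyl-2,3-dihydro-4H-pyran-4-one, via silyl aldol adduct 6 (not isolated)
Conditions: Ti(OiPr)4 (10 mol%), (S)-BINOL (20 mol%), 4 Å MS, Et2O, −20 °C; then CF3CO2H, CH2Cl2, 0 °C
Reagents that add atoms: none
Why: Catalytic asymmetric Mukaiyama aldol addition/cyclisation (formal hetero-Diels–Alder reaction): the chiral BINOL–titanium Lewis acid activates the aldehyde so that the CH2 terminus of diene 3 adds to its Si face, which sets C2 as R under catalyst control, and CF3CO2H then removes the silyl group and closes the ring by 6-endo-trig oxa-conjugate addition with loss of methanol.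

Step 5
Reactants: 8 dec-1-yne
Product: 9 1-bromodec-1-yne
Conditions: NBS, AgNO3 (10 mol%), acetone, rt
Reagents that add atoms: N-bromosuccinimide, O=C1CCC(=O)N1Br
Why: Silver-catalysed electrophilic bromination of a terminal alkyne (through the silver acetylide) by NBS is a standard, selective route to 1-bromoalkynes.

Step 6
Reactants: 9 1-bromodec-1-yne
Product: 11 (Z)-1-bromodec-1-ene, via bromoalkenylborane 10 (not isolated)
Conditions: (c-C6H11)2BH (made from BH3·SMe2 and cyclohexene, THF, 0 °C), THF, 0 °C to rt; then AcOH, 0 °C to rt
Reagents that add atoms: none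
Why: Hydroboration–protonolysis: dicyclohexylborane adds syn across the bromoalkyne with boron on the bromine-bearing carbon, and acetic acid cleaves the C–B bond with retention, so the two hydrogens end up cis and the alkene should be Z.

Step 7
Reactants: 7 (R)-2-(11-bromoundecyl)-6-methyl-2,3-dihydro-4H-pyran-4-one; 11 (Z)-1-bromodec-1-ene
Product: 12 (R)-2-[(Z)-henicos-12-en-1-yl]-6-methyl-2,3-dihydro-4H-pyran-4-one
Conditions: NiBr2(dme) (10 mol%), 4,4′-di-tert-butyl-2,2′-bipyridine (10 mol%), Zn dust (2 equiv), DMA, 25 °C; 11 in 1.5 equiv
Reagents that add atoms: none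
Why: Zinc reduces the nickel dibromide/bipyridine complex to zerovalent nickel, which adds oxidatively to the C(sp2)–Br bond of 11 with retention to give a divalent (Z)-alkenylnickel bromide, while monovalent nickel abstracts bromine from 7 to give the primary C11′ radical; capture of this radical gives a trivalent nickel species that reductively eliminates the C11′–C12′ bond, and zinc closes the cycle. The closest known reaction type is the nickel/bipyridine-catalysed reductive cross-electrophile coupling of alkenyl bromides with primary alkyl bromides, which is reported to proceed with retention of alkene geometry. No ring is closed and no stereocentre is created; the step only has to preserve the C2 centre and the Z geometry. Cross-coupling over homo-coupling is secured by the different activation modes of the two halides (two-electron oxidative addition at sp2 carbon, halogen abstraction at sp3 carbon) and by the excess of the cheaper partner 11. Z retention is secured by the non-conjugated, alkyl-substituted alkenyl–nickel bond, which has no easy isomerisation path at room temperature. Chemoselectivity is secured by the eleven-methylene spacer and by the electron-rich, β,β-disubstituted vinylogous ester C5=C6, a poor acceptor for a nucleophilic alkyl radical, and the neutral, base-free medium cannot open the ring by β-elimination, so C2 should not epimerise.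

**Compound list**

1 | pentane-2,4-dione (acetylacetone) | CC(=O)CC(C)=O | starting material
2 | (E)-4-methoxypent-3-en-2-one | CC(=O)/C=C(\C)OC | intermediate
3 | (E)-4-methoxy-2-(trimethylsilyloxy)penta-1,3-diene | C=C(O[Si](C)(C)C)/C=C(\C)OC | intermediate
4 | 12-bromododecan-1-ol | OCCCCCCCCCCCCBr | starting material
5 | 12-bromododecanal | O=CCCCCCCCCCCCBr | intermediate
6 | (2E,6R)-17-bromo-2-methoxy-6-(trimethylsilyloxy)heptadec-2-en-4-one | C/C(OC)=C\C(=O)C[C@H](O[Si](C)(C)C)CCCCCCCCCCCBr | intermediate
7 | (R)-2-(11-bromoundecyl)-6-methyl-2,3-dihydro-4H-pyran-4-one | BrCCCCCCCCCCC[C@@H]1CC(=O)C=C(C)O1 | intermediate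
8 | dec-1-yne | CCCCCCCCC#C | starting material
9 | 1-bromodec-1-yne | CCCCCCCCC#CBr | intermediate
10 | (Z)-(1-bromodec-1-en-1-yl)dicyclohexylborane | CCCCCCCC/C=C(\Br)B(C1CCCCC1)C1CCCCC1 | intermediate
11 | (Z)-1-bromodec-1-ene | CCCCCCCC/C=C\Br | intermediate
12 | (R)-2-[(Z)-henicos-12-en-1-yl]-6-methyl-2,3-dihydro-4H-pyran-4-one | CCCCCCCC/C=C\CCCCCCCCCCC[C@@H]1CC(=O)C=C(C)O1 | target

**Step count and risks**

Total step count: 7. Longest linear sequence: 4 steps (steps 1, 2, 4, 7).

Steps most likely to fail:

Step 7 (key coupling). The coupling may be eroded by homo-dimerisation of either bromide, by hydrodehalogenation, or by Z-to-E isomerisation at the alkenylnickel stage. The fallback sets out from 7 (with 11) and comes back to the route at 12. Direct zinc insertion into 7 (Zn dust, I2 cat., DMA, 70 °C) should give [11-[(2R)-6-methyl-4-oxo-3,4-dihydro-2H-pyran-2-yl]undecyl]zinc bromide F1, an organozinc halide that tolerates the ring carbonyl. A Negishi coupling of F1 with 11 (PdCl2(dppf) cat., THF/DMA, rt to 40 °C), a two-electron zerovalent/divalent palladium cycle that is stereoretentive for Z-alkenyl bromides, should then give 12.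

Step 4 (ring and stereocentre). The aldol addition may show insufficient facial selectivity or the opposite facial sense, or the methyl-substituted diene may add sluggishly and be lost to hydrolysis of the silyl dienol ether. The fallback sets out from 5 and comes back at 7.
- A Roskamp reaction of 5 with ethyl diazoacetate (SnCl2 cat., CH2Cl2) should give ethyl 14-bromo-3-oxotetradecanoate F2.
- Noyori hydrogenation (RuCl2[(R)-BINAP], H2, EtOH, 50 °C), whose sense with unbranched β-keto esters is firmly established, should give ethyl (R)-14-bromo-3-hydroxytetradecanoate F3.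
- Aminolysis with MeNHOMe·HCl/i-PrMgCl (THF, −20 °C) should give (R)-14-bromo-3-hydroxy-N-methoxy-N-methyltetradecanamide F4.
- Addition of prop-1-ynylmagnesium bromide (3 equiv, THF, 0 °C; Weinreb ketone synthesis) should give (R)-17-bromo-6-hydroxyheptadec-2-yn-4-one F5.
- 6-endo-dig oxacyclisation of the hydroxyl onto the ynone (AgOTf cat., CH2Cl2, rt) should give 7 with the carbinol configuration unchanged.

Step 6 (Z-alkenyl bromide). Migration of a cyclohexyl group from boron to the bromine-bearing carbon, incomplete protonolysis of the C–B bond, or partial loss of Z purity may lower the quality of 11, on which the geometry of the target depends. The fallback sets out from 8 and comes back at 11. Hydroboration of 8 with pinacolborane (Cp2Zr(H)Cl cat., Et3N cat., 60 °C) should give (E)-2-(dec-1-en-1-yl)-4,4,5,5-tetramethyl-1,3,2-dioxaborolane F6. Anti addition of Br2 (CH2Cl2, −78 °C) should give racemic 2-[(1R,2S)-1,2-dibromodecyl]-4,4,5,5-tetramethyl-1,3,2-dioxaborolane F7, which is not isolated. NaOMe/MeOH (−78 °C to rt) should then trigger anti elimination of boron and bromide, giving 11 with overall inversion of the alkene geometry.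

**Further compounds**

F1 | step 7 | [11-[(2R)-6-methyl-4-oxo-3,4-dihydro-2H-pyran-2-yl]undecyl]zinc bromide | Br[Zn]CCCCCCCCCCC[C@@H]1CC(=O)C=C(C)O1
F2 | step 4 | ethyl 14-bromo-3-oxotetradecanoate | CCOC(=O)CC(=O)CCCCCCCCCCCBr
F3 | step 4 | ethyl (R)-14-bromo-3-hydroxytetradecanoate | CCOC(=O)C[C@H](O)CCCCCCCCCCCBr
F4 | step 4 | (R)-14-bromo-3-hydroxy-N-methoxy-N-methyltetradecanamide | CON(C)C(=O)C[C@H](O)CCCCCCCCCCCBr
F5 | step 4 | (R)-17-bromo-6-hydroxyheptadec-2-yn-4-one | CC#CC(=O)C[C@H](O)CCCCCCCCCCCBr
F6 | step 6 | (E)-2-(dec-1-en-1-yl)-4,4,5,5-tetramethyl-1,3,2-dioxaborolane | CCCCCCCC/C=C/B1OC(C)(C)C(C)(C)O1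
F7 | step 6 | racemic 2-[(1R,2S)-1,2-dibromodecyl]-4,4,5,5-tetramethyl-1,3,2-dioxaborolane | CCCCCCCC[C@H](Br)[C@H](Br)B1OC(C)(C)C(C)(C)O1
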